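**Strategy**

The plan rests on the tetrahydrofuran ring that carries the syringyl unit (O7, C8, C1, C5 and C6 of the 3,7-dioxabicyclo[3.3.0]octane core). Its C1–C8 and C6–O7 bonds are read as the union of an aryl aldehyde C=O with a three-carbon unit that is nucleophilic at C1 and electrophilic at C6. This unit is stored as a cyclopropane fused to the lactone form of the other ring. In the key step MgI2 opens the cyclopropane, and the aldehyde, which already holds the complete erythro side chain, is taken up in a formal [3+2] cycloaddition that forms both bonds and two stereocenters. Lactone-to-ether adjustment and desilylation follow.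

Key step: step 11

Remark: ArG stands for 3-methoxy-4-(triisopropylsilyloxy)phenyl; ArS stands for 3,5-dimethoxy-4-{[(1S,2R)-1,3-bis(tert-butyldimethylsilyloxy)-1-ArG-propan-2-yl]oxy}phenyl.
Remark: compound 8 is taken as a catalogue compound; it is otherwise one step from (R)-4-benzyl-2-oxazolidinone and chloroacetyl chloride.
Remark: the sense of induction in step 7 is assumed to be that of the propionyl series (chelated magnesium enolate attacked anti to the benzyl group); the configurations of 4 and 11 should be confirmed before material is carried on.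

**Route**

Step 1
Reactants: 1 vanillin
Product: 2 3-methoxy-4-(triisopropylsilyloxy)benzaldehyde
Conditions: iPr3SiCl, imidazole, DMF, rt
Reagents that add atoms: triisopropylsilyl chloride, CC(C)[Si](Cl)(C(C)C)C(C)C
Why: Imidazole-promoted silylation of the phenol should give an aryl silyl ether that survives every later step until the final fluoride treatment.

Step 2
Reactants: 2 3-methoxy-4-(triisopropylsilyloxy)benzaldehyde
Product: 3 rac-1-ArG-prop-2-en-1-ol
Conditions: CH2=CHMgBr, THF, -78 to 0 °C; aq. NH4Cl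
Reagents that add atoms: vinylmagnesium bromide, C=C[Mg]Br
Why: Grignard 1,2-addition to the aryl aldehyde should give the racemic aryl vinyl carbinol.

Step 3
Reactants: 3 rac-1-ArG-prop-2-en-1-ol
Product: 4 (S)-1-ArG-prop-2-en-1-ol
Conditions: immobilised Candida antarctica lipase B, vinyl acetate, toluene, 30 °C, stopped shortly after half conversion; chromatography
Reagents that add atoms: none
Why: Lipase-catalysed kinetic resolution by transesterification should acylate the (R)-alcohol (aryl as the large group, vinyl as the medium group), so that the (S)-alcohol, which holds the future C4 configuration, is recovered.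

Step 4
Reactants: 4 (S)-1-ArG-prop-2-en-1-ol
Product: 5 (S)-1-ArG-prop-2-en-1-yl 3-oxobutanoate
Conditions: diketene, DMAP (cat.), CH2Cl2, -10 to 0 °C
Reagents that add atoms: diketene, C=C1CC(=O)O1
Why: DMAP-catalysed acetoacetylation with diketene acylates the oxygen only and should leave the labile allylic stereocenter untouched at low temperature.

Step 5
Reactants: 5 (S)-1-ArG-prop-2-en-1-yl 3-oxobutanoate
Product: 6 (1R,4S,5S)-1-acetyl-4-ArG-3-oxabicyclo[3.1.0]hexan-2-one
Conditions: Mn(OAc)3·2H2O (2.2 equiv), Cu(OAc)2·H2O (1 equiv), AcOH, 25 to 40 °C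
Reagents that add atoms: none
Why: In this oxidative free-radical cyclisation (trivalent manganese with divalent copper), the α-radical of the acetoacetate should close 5-exo-trig onto the vinyl group with the aryl group pseudo-equatorial (aryl trans to the new CH2), and copper-mediated oxidation of the primary radical should be followed by 3-exo closure onto the dicarbonyl carbon, as known for 1-arylallyl acetoacetates.

Step 6
Reactants: 7 4-bromo-2,6-dimethoxyphenol; 8 (R)-4-benzyl-3-(chloroacetyl)oxazolidin-2-one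
Product: 9 (R)-4-benzyl-3-[(4-bromo-2,6-dimethoxyphenoxy)acetyl]oxazolidin-2-one
Conditions: K2CO3, NaI (cat.), acetone, 50 °C
Reagents that add atoms: none
Why: Williamson etherification of the phenoxide with the activated α-chloro imide (iodide-assisted SN2) should outpace attack at the imide carbonyl.

Step 7
Reactants: 9 (R)-4-benzyl-3-[(4-bromo-2,6-dimethoxyphenoxy)acetyl]oxazolidin-2-one; 2 3-methoxy-4-(triisopropylsilyloxy)benzaldehyde
Product: 11 (R)-4-benzyl-3-[(2S,3S)-2-(4-bromo-2,6-dimethoxyphenoxy)-3-hydroxy-3-ArG-propanoyl]oxazolidin-2-one, via trimethylsilyl ether 10 (not isolated)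
Conditions: MgCl2 (0.2 equiv), Et3N, Me3SiCl, EtOAc, rt; then AcOH-THF-H2O
Reagents that add atoms: none
Why: In this MgCl2-catalysed direct anti-aldol reaction of an N-acyloxazolidinone (Evans type), the chelated Z-enolate should be attacked on the face opposite the benzyl group through a boat transition state, which sets C2 and, anti to it, C3 (erythro), while silyl trapping prevents retro-aldol.

Step 8
Reactants: 11 anti-aldol imide
Product: 12 (1S,2R)-2-(4-bromo-2,6-dimethoxyphenoxy)-1-ArG-propane-1,3-diol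
Conditions: NaBH4, THF-H2O, 0 °C to rt
Reagents that add atoms: none
Why: Borohydride reduction of the exocyclic imide carbonyl should release the auxiliary and give the erythro 1,3-diol without touching either stereocenter.

Step 9
Reactants: 12 erythro diol
Product: 13 1,3-bis(tert-butyldimethylsilyl) ether of 12
Conditions: tBuMe2SiOTf, 2,6-lutidine, CH2Cl2, 0 °C
Reagents that add atoms: tert-butyldimethylsilyl triflate, CC(C)(C)[Si](C)(C)OS(=O)(=O)C(F)(F)F
Why: The silyl triflate should silylate the primary and the hindered benzylic hydroxyl alike, giving ethers that tolerate organolithium, MgI2, hydride and sulfonylation conditions.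

Step 10
Reactants: 13 bis-silyl ether aryl bromide
Product: 15 ArS-CHO (4-{[(1S,2R)-1,3-bis(tert-butyldimethylsilyloxy)-1-ArG-propan-2-yl]oxy}-3,5-dimethoxybenzaldehyde), via aryllithium 14 (not isolated)
Conditions: n-BuLi, THF, -78 °C; DMF; aq. NH4Cl
Reagents that add atoms: N,N-dimethylformamide, CN(C)C=O
Why: Bromine-lithium exchange on the electron-rich aryl bromide followed by formylation with DMF (Bouveault reaction) should unmask the aldehyde that had to be absent during the aldol step.

Step 11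
Reactants: 6 (1R,4S,5S)-1-acetyl-4-ArG-3-oxabicyclo[3.1.0]hexan-2-one; 15 ArS-CHO
Product: 19 (1S,4S,5R,8S)-4-ArG-8-ArS-3,7-dioxabicyclo[3.3.0]octan-2-one, via iodo magnesium enolate 16 (not isolated), via magnesium aldolate 17 (not isolated), via acetyl furofuranone 18 (not isolated)
Conditions: MgI2 (1.2 equiv), THF, 60 °C; then K2CO3 (0.3 equiv), MeOH, 0 °C to rt
Reagents that add atoms: none
Why: Proposed new method: MgI2 should bind the 1,3-dicarbonyl unit of 6 and deliver iodide to the cyclopropane CH2 (C6) in an SN2 homo-conjugate opening, giving the chelated enolate 16, which adds reversibly to aldehyde 15; the alkoxide of 17 then displaces iodide in a 5-exo-tet O-alkylation that closes the tetrahydrofuran ring (18) and regenerates MgI2, and methoxide finally removes the angular acetyl group by retro-Claisen cleavage with protonation on the convex face. The closest known reactions are the MgI2-promoted formal cycloadditions of acceptor cyclopropanes lacking a donor group with imines and nitrones, and the iodide/Lewis acid ring-opening aldol reactions of cyclopropyl ketones; an aldehyde with a lactone-fused 1-acyl cyclopropane is new. C1 is controlled by the existing ring: only the adduct whose new C1–C8 bond is cis to the CH2I arm can cyclise to the cis-fused bicycle, while the trans adduct returns by retro-aldol. C8 is set under Curtin–Hammett control, the exo-aryl adduct closing faster because only an endo aryl group is forced into the concave face; C4 and C5 are carried over from 6. The step needs iodide attack at C6 in preference to the benzylic lactone carbon C4, and C–C bond formation in preference to O-alkylation of the enolate (dihydrofuran formation). Strain, double activation of the C1–C6 bond and chelation of both enolate oxygens by magnesium are expected to secure this, and the ring-fused enolate formed on deacetylation cannot align its C8–O7 bond for β-elimination.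

Step 12
Reactants: 19 furofuranone
Product: 20 {(2S,3R,4R)-2-ArS-4-[(S)-hydroxy(ArG)methyl]oxolan-3-yl}methanol
Conditions: LiBH4, THF, MeOH (1 equiv), 0 °C to rt
Reagents that add atoms: none
Why: Borohydride reduction of the lactone should give the 1,4-diol and leave the silyl ethers, the benzylic ethers and all stereocenters untouched.

Step 13
Reactants: 20 diol
Product: 22 4,4''-bis-O-triisopropylsilyl-7'',9''-bis-O-tert-butyldimethylsilyl hedyotol C, via primary mesylate 21 (not isolated)
Conditions: MsCl (1.05 equiv), pyridine, CH2Cl2, 0 °C to rt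
Reagents that add atoms: none
Why: Selective sulfonylation of the primary hydroxyl followed by intramolecular Williamson etherification (5-exo-tet) by the benzylic hydroxyl should close the second tetrahydrofuran with retention at the benzylic carbon, the usual end-game for furofuranones.

Step 14
Reactants: 22 tetrasilyl ether
Product: 23 Hedyotol C
Conditions: Bu4NF, AcOH, THF, 0 °C to rt
Reagents that add atoms: none
Why: Buffered fluoride should cleave the two aryl and two alkyl silyl ethers without acid (which would epimerise the benzylic ethers) and without strong base.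

**Compound list**

1 | vanillin | COc1cc(C=O)ccc1O | starting material
2 | 3-methoxy-4-(triisopropylsilyloxy)benzaldehyde | COc1cc(C=O)ccc1O[Si](C(C)C)(C(C)C)C(C)C | intermediate
3 | rac-1-[3-methoxy-4-(triisopropylsilyloxy)phenyl]prop-2-en-1-ol | C=CC(O)c1ccc(O[Si](C(C)C)(C(C)C)C(C)C)c(OC)c1 | intermediate
4 | (S)-1-[3-methoxy-4-(triisopropylsilyloxy)phenyl]prop-2-en-1-ol | C=C[C@H](O)c1ccc(O[Si](C(C)C)(C(C)C)C(C)C)c(OC)c1 | intermediate
5 | (S)-1-[3-methoxy-4-(triisopropylsilyloxy)phenyl]prop-2-en-1-yl 3-oxobutanoate | C=C[C@H](OC(=O)CC(C)=O)c1ccc(O[Si](C(C)C)(C(C)C)C(C)C)c(OC)c1 | intermediate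
6 | (1R,4S,5S)-1-acetyl-4-[3-methoxy-4-(triisopropylsilyloxy)phenyl]-3-oxabicyclo[3.1.0]hexan-2-one (aryl trans to the cyclopropane CH2) | CC(=O)[C@@]12C[C@@H]1[C@@H](c3ccc(O[Si](C(C)C)(C(C)C)C(C)C)c(OC)c3)OC2=O | intermediate
7 | 4-bromo-2,6-dimethoxyphenol | COc1cc(Br)cc(OC)c1O | starting material
8 | (R)-4-benzyl-3-(chloroacetyl)oxazolidin-2-one | O=C(CCl)N1[C@H](Cc2ccccc2)COC1=O | starting material
9 | (R)-4-benzyl-3-[(4-bromo-2,6-dimethoxyphenoxy)acetyl]oxazolidin-2-one | COc1cc(Br)cc(OC)c1OCC(=O)N1[C@H](Cc2ccccc2)COC1=O | intermediate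
10 | O-trimethylsilyl ether of 11 | COc1cc(Br)cc(OC)c1O[C@H](C(=O)N1[C@H](Cc2ccccc2)COC1=O)[C@@H](O[Si](C)(C)C)c1ccc(O[Si](C(C)C)(C(C)C)C(C)C)c(OC)c1 | intermediate
11 | (R)-4-benzyl-3-[(2S,3S)-2-(4-bromo-2,6-dimethoxyphenoxy)-3-hydroxy-3-(3-methoxy-4-triisopropylsilyloxyphenyl)propanoyl]oxazolidin-2-one (anti) | COc1cc(Br)cc(OC)c1O[C@H](C(=O)N1[C@H](Cc2ccccc2)COC1=O)[C@@H](O)c1ccc(O[Si](C(C)C)(C(C)C)C(C)C)c(OC)c1 | intermediate
12 | (1S,2R)-2-(4-bromo-2,6-dimethoxyphenoxy)-1-[3-methoxy-4-(triisopropylsilyloxy)phenyl]propane-1,3-diol (erythro) | COc1cc(Br)cc(OC)c1O[C@H](CO)[C@@H](O)c1ccc(O[Si](C(C)C)(C(C)C)C(C)C)c(OC)c1 | intermediate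
13 | 1,3-bis(tert-butyldimethylsilyl) ether of 12 | COc1cc(Br)cc(OC)c1O[C@H](CO[Si](C)(C)C(C)(C)C)[C@@H](O[Si](C)(C)C(C)(C)C)c1ccc(O[Si](C(C)C)(C(C)C)C(C)C)c(OC)c1 | intermediate
14 | aryllithium from 13 (lithium in place of bromine) | COc1cc([Li])cc(OC)c1O[C@H](CO[Si](C)(C)C(C)(C)C)[C@@H](O[Si](C)(C)C(C)(C)C)c1ccc(O[Si](C(C)C)(C(C)C)C(C)C)c(OC)c1 | intermediate
15 | 4-{[(1S,2R)-1,3-bis(tert-butyldimethylsilyloxy)-1-(3-methoxy-4-triisopropylsilyloxyphenyl)propan-2-yl]oxy}-3,5-dimethoxybenzaldehyde | COc1cc(C=O)cc(OC)c1O[C@H](CO[Si](C)(C)C(C)(C)C)[C@@H](O[Si](C)(C)C(C)(C)C)c1ccc(O[Si](C(C)C)(C(C)C)C(C)C)c(OC)c1 | intermediate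
16 | iodomagnesium enolate of trans-3-acetyl-4-(iodomethyl)-5-ArG-dihydrofuran-2-one | CC(=O)C1=C(O[Mg]I)O[C@H](c2ccc(O[Si](C(C)C)(C(C)C)C(C)C)c(OC)c2)[C@H]1CI | intermediate
17 | iodomagnesium alkoxide of the aldol adduct of 16 and 15 (new C–C bond cis to CH2I) | COc1cc([C@H]2OC(=O)[C@](C(C)=O)([C@H](O[Mg]I)c3cc(OC)c(O[C@H](CO[Si](C)(C)C(C)(C)C)[C@@H](O[Si](C)(C)C(C)(C)C)c4ccc(O[Si](C(C)C)(C(C)C)C(C)C)c(OC)c4)c(OC)c3)[C@@H]2CI)ccc1O[Si](C(C)C)(C(C)C)C(C)C | intermediate
18 | 1-acetyl derivative of 19 (acetyl on the ring-fusion carbon C1) | COc1cc([C@H]2OC(=O)[C@@]3(C(C)=O)[C@@H]2CO[C@@H]3c2cc(OC)c(O[C@H](CO[Si](C)(C)C(C)(C)C)[C@@H](O[Si](C)(C)C(C)(C)C)c3ccc(O[Si](C(C)C)(C(C)C)C(C)C)c(OC)c3)c(OC)c2)ccc1O[Si](C(C)C)(C(C)C)C(C)C | intermediate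
19 | (1S,4S,5R,8S)-4-ArG-8-ArS-3,7-dioxabicyclo[3.3.0]octan-2-one (cis-fused, both aryl groups exo) | COc1cc([C@H]2OC(=O)[C@H]3[C@@H]2CO[C@@H]3c2cc(OC)c(O[C@H](CO[Si](C)(C)C(C)(C)C)[C@@H](O[Si](C)(C)C(C)(C)C)c3ccc(O[Si](C(C)C)(C(C)C)C(C)C)c(OC)c3)c(OC)c2)ccc1O[Si](C(C)C)(C(C)C)C(C)C | intermediate
20 | {(2S,3R,4R)-2-ArS-4-[(S)-hydroxy(ArG)methyl]oxolan-3-yl}methanol | COc1cc([C@@H](O)[C@H]2CO[C@H](c3cc(OC)c(O[C@H](CO[Si](C)(C)C(C)(C)C)[C@@H](O[Si](C)(C)C(C)(C)C)c4ccc(O[Si](C(C)C)(C(C)C)C(C)C)c(OC)c4)c(OC)c3)[C@H]2CO)ccc1O[Si](C(C)C)(C(C)C)C(C)C | intermediate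
21 | primary methanesulfonate of 20 | COc1cc([C@@H](O)[C@H]2CO[C@H](c3cc(OC)c(O[C@H](CO[Si](C)(C)C(C)(C)C)[C@@H](O[Si](C)(C)C(C)(C)C)c4ccc(O[Si](C(C)C)(C(C)C)C(C)C)c(OC)c4)c(OC)c3)[C@H]2COS(C)(=O)=O)ccc1O[Si](C(C)C)(C(C)C)C(C)C | intermediate
22 | 4,4''-bis-O-triisopropylsilyl-7'',9''-bis-O-tert-butyldimethylsilyl hedyotol C | COc1cc([C@H]2OC[C@H]3[C@@H]2CO[C@@H]3c2cc(OC)c(O[C@H](CO[Si](C)(C)C(C)(C)C)[C@@H](O[Si](C)(C)C(C)(C)C)c3ccc(O[Si](C(C)C)(C(C)C)C(C)C)c(OC)c3)c(OC)c2)ccc1O[Si](C(C)C)(C(C)C)C(C)C | intermediate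
23 | Hedyotol C | COc1cc([C@H]2OC[C@H]3[C@@H]2CO[C@@H]3c2cc(OC)c(O[C@H](CO)[C@@H](O)c3ccc(O)c(OC)c3)c(OC)c2)ccc1O | target

**Step count and risks**

Total step count: 14. Longest linear sequence: 9 steps (steps 6 to 14, or steps 1 to 5 and 11 to 14).

Steps most likely to fail:

1. Step 11 (proposed new method). Iodide may attack the benzylic lactone carbon instead of the cyclopropane CH2. The ring-opened enolate may close through its ketone oxygen to a dihydrofuran before it adds to the electron-rich aldehyde. The two faces at C8 may not be differentiated well enough. The fallback uses known chemistry and forms the two bonds one after the other; it sets out from 6 and 15 and comes back at 19. Aldehyde 15 would be reduced with NaBH4 to the benzylic alcohol F1. Acid-catalysed homo-conjugate opening of cyclopropane 6 by this alcohol (Sc(OTf)3 cat., CH2Cl2), as is known for 1-acetyl cyclopropane lactones and benzylic alcohols, would give the trans 3-acetyl-4-(benzyloxymethyl) lactone F2 with the C6–O7 bond in place. DDQ-mediated oxidative cyclisation of the electron-rich benzylic ether (hydride abstraction to the oxocarbenium ion, trapped by the enol of the keto lactone) would then form C1–C8 and give 18. Deacetylation with K2CO3 in MeOH as in the main route would lead to 19.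

2. Step 7. Additional chelation of magnesium by the aryloxy and methoxy oxygens may erode the anti and the facial selectivity, and retro-aldol may compete with silyl trapping. The fallback sets out from 7 and 2 and comes back at 13. Phenol 7 would be alkylated with (S)-4-benzyl-3-(chloroacetyl)oxazolidin-2-one to the enantiomeric-auxiliary imide F3. A boron-mediated Evans syn-aldol reaction (Bu2BOTf, iPr2NEt, then 2) would give the syn adduct F4, and NaBH4 would give the threo diol F5. Silylation of the primary hydroxyl (tBuMe2SiCl, imidazole) would give F6, and Dess–Martin oxidation the aryl ketone F7. Chelation-controlled reduction with Zn(BH4)2 would give the erythro alcohol F8, and tBuMe2SiOTf would convert it into 13.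

3. Step 5. The electron-rich allylic ester may ionise in acetic acid, with loss of enantiomeric purity or allylic transposition, and the radical cyclisation may be only moderately diastereoselective. The fallback sets out from 5 and comes back at 6. Diazo transfer (4-acetamidobenzenesulfonyl azide, Et3N, MeCN) would give the diazo acetoacetate F9, and intramolecular cyclopropanation with Rh2(OAc)4 (cat.) in CH2Cl2 under neutral conditions would give 6.

Further compounds
F1 | step 11 | benzylic alcohol from 15 (CH2OH in place of CHO) | COc1cc(CO)cc(OC)c1O[C@H](CO[Si](C)(C)C(C)(C)C)[C@@H](O[Si](C)(C)C(C)(C)C)c1ccc(O[Si](C(C)C)(C(C)C)C(C)C)c(OC)c1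
F2 | step 11 | trans-3-acetyl-5-ArG-4-[(ArS-methoxy)methyl]dihydrofuran-2-one (C3 epimerisable) | CC(=O)C1C(=O)O[C@H](c2ccc(O[Si](C(C)C)(C(C)C)C(C)C)c(OC)c2)[C@H]1COCc1cc(OC)c(O[C@H](CO[Si](C)(C)C(C)(C)C)[C@@H](O[Si](C)(C)C(C)(C)C)c2ccc(O[Si](C(C)C)(C(C)C)C(C)C)c(OC)c2)c(OC)c1
F3 | step 7 | (S)-4-benzyl-3-[(4-bromo-2,6-dimethoxyphenoxy)acetyl]oxazolidin-2-one | COc1cc(Br)cc(OC)c1OCC(=O)N1[C@@H](Cc2ccccc2)COC1=O
F4 | step 7 | (S)-4-benzyl-3-[(2S,3R)-2-(4-bromo-2,6-dimethoxyphenoxy)-3-hydroxy-3-ArG-propanoyl]oxazolidin-2-one (syn) | COc1cc(Br)cc(OC)c1O[C@H](C(=O)N1[C@@H](Cc2ccccc2)COC1=O)[C@H](O)c1ccc(O[Si](C(C)C)(C(C)C)C(C)C)c(OC)c1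
F5 | step 7 | (1R,2R)-2-(4-bromo-2,6-dimethoxyphenoxy)-1-ArG-propane-1,3-diol (threo) | COc1cc(Br)cc(OC)c1O[C@H](CO)[C@H](O)c1ccc(O[Si](C(C)C)(C(C)C)C(C)C)c(OC)c1
F6 | step 7 | 3-O-tert-butyldimethylsilyl ether of F5 | COc1cc(Br)cc(OC)c1O[C@H](CO[Si](C)(C)C(C)(C)C)[C@H](O)c1ccc(O[Si](C(C)C)(C(C)C)C(C)C)c(OC)c1
F7 | step 7 | (R)-2-(4-bromo-2,6-dimethoxyphenoxy)-3-(tert-butyldimethylsilyloxy)-1-ArG-propan-1-one | COc1cc(Br)cc(OC)c1O[C@H](CO[Si](C)(C)C(C)(C)C)C(=O)c1ccc(O[Si](C(C)C)(C(C)C)C(C)C)c(OC)c1
F8 | step 7 | (1S,2R)-2-(4-bromo-2,6-dimethoxyphenoxy)-3-(tert-butyldimethylsilyloxy)-1-ArG-propan-1-ol (erythro) | COc1cc(Br)cc(OC)c1O[C@H](CO[Si](C)(C)C(C)(C)C)[C@@H](O)c1ccc(O[Si](C(C)C)(C(C)C)C(C)C)c(OC)c1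
F9 | step 5 | (S)-1-ArG-prop-2-en-1-yl 2-diazo-3-oxobutanoate | C=C[C@H](OC(=O)C(=[N+]=[N-])C(C)=O)c1ccc(O[Si](C(C)C)(C(C)C)C(C)C)c(OC)c1
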